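Ring B is grown from a 2-pyrone instead of being bought as an arene. Its oxygen sits on C5', 1,4 to C2' (the carbon holding the 4-hydroxybenzyl group) and 1,3 to C1' (the carbon holding the ethylene bridge). This is the pattern that remains when a 5-acyl-6-alkyl-2-pyrone adds a ketene acetal across C6 and C3 and then expels CO2 and an alcohol. One operation therefore forms C1'-C6' and C4'-C5', closes ring B, installs its protected phenol, and leaves the activating carbonyl as the future benzylic CH2. The precursor is a 5-[4-(benzyloxy)benzoyl]-2-pyrone whose C6 carries the complete benzyl-protected ring A through the CH2CH2 bridge.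

Key step: step 11

Remarks on the chemistry
- **Locants.** Ring A: C1 bridge, C2 and C6 4-oxybenzyl, C3 OH, C4 H, C5 OMe. Ring B: C1' bridge, C2' benzyl, C5' OH.
- **Abbreviation.** ArA = 3-(benzyloxy)-2,6-bis[4-(benzyloxy)benzyl]-5-methoxyphenyl.
- **Stereochemistry.** The target has no stereocentre. The bridged cycloadduct and the diaryl carbinol are racemic, and their stereocentres disappear in the next event.
- **Ring A.** The three-carbon chain is coupled to the aryl bromide while both ortho positions are still free. The two benzyl groups then enter by cross-coupling at bromines that the resorcinol-ether directing effect places at C2 and C6. A Friedel-Crafts benzylation could also reach C4 and could oligomerise.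
- **Pyrone.** The ring is closed from a β-keto ester, in which only the ketone oxygen can lactonise, and the aroyl group is attached afterwards. An unsymmetrical 1,3-diketone would offer two enol oxygens and so two isomeric pyrones.
- **Ketene acetal.** It carries benzyl groups so that the new ring B oxygen is freed in the final hydrogenolysis. A methyl or ethyl ether there could not be distinguished from the ring A methoxy group. Benzyl ketene acetals suffer O-to-C benzyl shift when overheated, so this one is not distilled and is used at 110 °C or below.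

Step 1
Reactants: 1 3-bromo-5-methoxyphenol
Product: 2 1-(benzyloxy)-3-bromo-5-methoxybenzene
Conditions: BnBr (1.1 equiv), K2CO3, DMF, rt
Reagents that add atoms: benzyl bromide BrCc1ccccc1
Why: Williamson ether synthesis on the only acidic OH; the aryl bromide and the methyl ether are inert to K2CO3 and BnBr.

Step 2
Reactants: 2 1-(benzyloxy)-3-bromo-5-methoxybenzene; 3 (3-ethoxy-3-oxopropyl)zinc bromide (commercial THF solution)
Product: 4 ethyl 3-[3-(benzyloxy)-5-methoxyphenyl]propanoate
Conditions: Pd(OAc)2 (2 mol%), SPhos (4 mol%), THF, 50 °C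
Reagents that add atoms: none
Why: Negishi coupling of a primary alkylzinc homoenolate with an aryl bromide that has two free ortho positions; the bulky biaryl phosphine should make reductive elimination faster than β-hydride elimination, and the zinc reagent tolerates its own ester.

Step 3
Reactants: 4 ethyl 3-[3-(benzyloxy)-5-methoxyphenyl]propanoate
Product: 5 ethyl 3-[3-(benzyloxy)-2,6-dibromo-5-methoxyphenyl]propanoate
Conditions: NBS (2.1 equiv), MeCN, 0 °C to rt, dark
Reagents that add atoms: N-bromosuccinimide O=C1CCC(=O)N1Br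
Why: Ionic electrophilic aromatic bromination in which each alkoxy group of a resorcinol diether directs para, so the bromines should go to C2 and C6, while C4 between the two oxygens is the least reactive site and the unactivated O-benzyl ring is not attacked.

Step 4
Reactants: 5 ethyl 3-[3-(benzyloxy)-2,6-dibromo-5-methoxyphenyl]propanoate; 6 4-(benzyloxy)benzyl chloride (3 equiv)
Product: 8 ethyl 3-ArA-propanoate, via benzylzinc chloride 7 (not isolated)
Conditions: 6, Zn dust, LiCl, THF, rt; then 5, Pd(OAc)2 (4 mol%), SPhos (8 mol%), THF, 50 °C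
Reagents that add atoms: none
Why: LiCl-promoted zinc insertion into the benzylic chloride followed by a twofold Negishi coupling; the benzylzinc reagent has no β-hydrogen and spares the ester, and Pd(OAc)2/SPhos is a catalyst type that accepts electron-rich, di-ortho-substituted aryl bromides.

Step 5
Reactants: 8 ethyl 3-ArA-propanoate; 9 tert-butyl acetate (4 equiv)
Product: 11 tert-butyl 5-ArA-3-oxopentanoate, via lithium enolate 10 (not isolated)
Conditions: 9, LiN(iPr)2 (4 equiv), THF, -78 °C; then 8, -78 to 0 °C; cold 1 M HCl quench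
Reagents that add atoms: none
Why: Crossed Claisen condensation in which the hindered tert-butyl acetate enolate does not self-condense at low temperature, and its excess drives the reaction by deprotonating the β-keto ester as it forms.

Step 6
Reactants: 11 tert-butyl 5-ArA-3-oxopentanoate; 12 methyl propiolate (1.3 equiv)
Product: 14 tert-butyl 6-(2-ArA-ethyl)-2-oxo-2H-pyran-5-carboxylate, via Michael adduct 13 (not isolated)
Conditions: Cs2CO3 (0.2 equiv), MeCN, 0 °C to rt; then solvent switch to toluene, 4 Å MS, 110 °C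
Reagents that add atoms: none
Why: Base-catalysed Michael addition of the β-keto ester carbon to the propiolate and enol lactonisation (the classical 2-pyrone synthesis); the delocalised anion of 13 equilibrates the alkene geometry, only the ketone oxygen can close the lactone so the chain ends at C6 and the ester at C5, and removal of methanol pulls the equilibrium.

Step 7
Reactants: 14 tert-butyl 6-(2-ArA-ethyl)-2-oxo-2H-pyran-5-carboxylate
Product: 15 6-(2-ArA-ethyl)-2-oxo-2H-pyran-5-carboxylic acid
Conditions: TFA/CH2Cl2 (1:4), 0 °C to rt, short contact time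
Reagents that add atoms: none
Why: Acidolysis of the tert-butyl ester with loss of isobutene; the 2-pyrone is acid-stable, and the aryl benzyl ethers and diarylmethane units should tolerate brief exposure to dilute TFA at or below room temperature.

Step 8
Reactants: 15 6-(2-ArA-ethyl)-2-oxo-2H-pyran-5-carboxylic acid; 16 1-(benzyloxy)-4-bromobenzene (1.3 equiv)
Product: 19 5-[4-(benzyloxy)benzoyl]-6-(2-ArA-ethyl)-2H-pyran-2-one, via pyrone acid chloride 17 (not isolated), via arylzinc chloride 18 (not isolated)
Conditions: 15, (COCl)2, DMF (cat.), CH2Cl2, 0 °C to rt, evaporate; 16, nBuLi, THF, -78 °C, then ZnCl2, to 0 °C; combine, Pd(PPh3)4 (5 mol%), THF, 0 °C to rt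
Reagents that add atoms: none
Why: Acid chloride formation followed by acylative Negishi coupling; zerovalent palladium inserts into the C(O)-Cl bond at 0 °C, the arylzinc reagent is too mild to add to the pyrone or to the ketone formed, and no base is present that could deprotonate the acidified CH2 on C6.

Step 9
Reactants: 20 bromoacetaldehyde diethyl acetal
Product: 21 bromoacetaldehyde dibenzyl acetal [2-bromo-1,1-bis(benzyloxy)ethane]
Conditions: BnOH (2.2 equiv), TsOH·H2O (cat.), 110 °C, EtOH distilled off
Reagents that add atoms: benzyl alcohol OCc1ccccc1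
Why: Acid-catalysed transacetalisation driven to completion by removing the lower-boiling ethanol.

Step 10
Reactants: 21 bromoacetaldehyde dibenzyl acetal
Product: 22 1,1-bis(benzyloxy)ethene
Conditions: KOtBu (1.3 equiv), THF, 0 to 40 °C; filtration through basic Al2O3 (pentane/Et2O, 1% Et3N), no distillation, stored cold over K2CO3
Reagents that add atoms: none
Why: E2 dehydrobromination of a bromoacetal with a hindered alkoxide, the classical ketene acetal synthesis; acid-free and non-thermal isolation guards against hydrolysis and benzyl migration.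

Step 11
Reactants: 19 5-[4-(benzyloxy)benzoyl]-6-(2-ArA-ethyl)-2H-pyran-2-one; 22 1,1-bis(benzyloxy)ethene (4 equiv, in two portions)
Product: 25 [4-(benzyloxy)phenyl][4-(benzyloxy)-2-(2-ArA-ethyl)phenyl]methanone, via bridged lactone 23 (not isolated), via cyclohexadiene ketal 24 (not isolated)
Conditions: toluene, K2CO3 (solid, acid scavenger), sealed tube, 110 °C; DBU (cat.), rt, if 24 persists
Reagents that add atoms: none
Why: This is an inverse-electron-demand Diels-Alder reaction of an acceptor-substituted 2-pyrone with a ketene acetal, the reaction type that converts coumalates and 5-acyl-2-pyrones into para-alkoxy aryl carbonyl compounds. The electron-rich CH2 of 22 bonds to pyrone C6, which is both the β-carbon of the aroyl enone and the δ-carbon of the lactone dienoate, and the acetal carbon bonds to C3, so C1'-C6' and C4'-C5' form and ring B closes as the six-membered carbocycle of 23 by intermolecular [4+2] addition. Retro-[4+2] loss of CO2 gives 24, whose ring CH2 is vinylogously acidified by the aroyl group, so benzyl alcohol leaves by 1,2-elimination and the ring aromatises. No stereocentre survives, since those of 23 vanish with CO2. The only selectivity needed is orientation, and the matched polarisation of diene and dienophile secures it by placing OBn para to the aroyl-bearing C2' and meta to C1'. Capture of a dipolar intermediate by the aroyl oxygen would be reversible whereas CO2 loss is not, and 110 °C stays below the range in which 22 undergoes O-to-C benzyl shift.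

Step 12
Reactants: 25 [4-(benzyloxy)phenyl][4-(benzyloxy)-2-(2-ArA-ethyl)phenyl]methanone
Product: 26 [4-(benzyloxy)phenyl][4-(benzyloxy)-2-(2-ArA-ethyl)phenyl]methanol (racemic)
Conditions: NaBH4 (excess), THF/MeOH, 0 to 50 °C
Reagents that add atoms: none
Why: Hydride reduction of the diaryl ketone, the only group in 25 that NaBH4 can reduce; it is done before debenzylation because a 4,4'-dihydroxybenzophenone would resist reduction, and the new stereocentre forms racemic and is erased in step 13.

Step 13
Reactants: 26 [4-(benzyloxy)phenyl][4-(benzyloxy)-2-(2-ArA-ethyl)phenyl]methanol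
Product: 27 2,4-bis(4-hydroxybenzyl)-3-{2-[5-hydroxy-2-(4-hydroxybenzyl)phenyl]ethyl}-5-methoxyphenol (CNP0147493.0)
Conditions: H2 (3 bar), 10% Pd/C, THF/EtOH, AcOH (5 vol%), rt
Reagents that add atoms: none
Why: Catalytic hydrogenolysis should cleave the five O-benzyl bonds and the doubly benzylic, para-oxygen-activated C-OH bond in one operation, while the methyl ether, the diarylmethane C-C bonds and the arenes are inert at low pressure.

Compound list
1 | 3-bromo-5-methoxyphenol | COc1cc(O)cc(Br)c1 | starting material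
2 | 1-(benzyloxy)-3-bromo-5-methoxybenzene | COc1cc(Br)cc(OCc2ccccc2)c1 | intermediate
3 | (3-ethoxy-3-oxopropyl)zinc bromide | CCOC(=O)CC[Zn]Br | starting material
4 | ethyl 3-[3-(benzyloxy)-5-methoxyphenyl]propanoate | CCOC(=O)CCc1cc(OC)cc(OCc2ccccc2)c1 | intermediate
5 | ethyl 3-[3-(benzyloxy)-2,6-dibromo-5-methoxyphenyl]propanoate | CCOC(=O)CCc1c(Br)c(OC)cc(OCc2ccccc2)c1Br | intermediate
6 | 4-(benzyloxy)benzyl chloride | ClCc1ccc(OCc2ccccc2)cc1 | starting material
7 | [4-(benzyloxy)benzyl]zinc chloride (LiCl-solvated, not isolated) | Cl[Zn]Cc1ccc(OCc2ccccc2)cc1 | intermediate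
8 | ethyl 3-{3-(benzyloxy)-2,6-bis[4-(benzyloxy)benzyl]-5-methoxyphenyl}propanoate | CCOC(=O)CCc1c(Cc2ccc(OCc3ccccc3)cc2)c(OC)cc(OCc2ccccc2)c1Cc1ccc(OCc2ccccc2)cc1 | intermediate
9 | tert-butyl acetate | CC(=O)OC(C)(C)C | starting material
10 | lithium enolate of tert-butyl acetate (not isolated) | [Li]OC(=C)OC(C)(C)C | intermediate
11 | tert-butyl 5-{3-(benzyloxy)-2,6-bis[4-(benzyloxy)benzyl]-5-methoxyphenyl}-3-oxopentanoate | CC(C)(C)OC(=O)CC(=O)CCc1c(Cc2ccc(OCc3ccccc3)cc2)c(OC)cc(OCc2ccccc2)c1Cc1ccc(OCc2ccccc2)cc1 | intermediate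
12 | methyl propiolate | C#CC(=O)OC | starting material
13 | 1-tert-butyl 5-methyl 2-(3-ArA-propanoyl)pent-3-enedioate (E/Z mixture, not isolated) | COC(=O)C=CC(C(=O)OC(C)(C)C)C(=O)CCc1c(Cc2ccc(OCc3ccccc3)cc2)c(OC)cc(OCc2ccccc2)c1Cc1ccc(OCc2ccccc2)cc1 | intermediate
14 | tert-butyl 6-(2-ArA-ethyl)-2-oxo-2H-pyran-5-carboxylate | CC(C)(C)OC(=O)c1ccc(=O)oc1CCc1c(Cc2ccc(OCc3ccccc3)cc2)c(OC)cc(OCc2ccccc2)c1Cc1ccc(OCc2ccccc2)cc1 | intermediate
15 | 6-(2-ArA-ethyl)-2-oxo-2H-pyran-5-carboxylic acid | OC(=O)c1ccc(=O)oc1CCc1c(Cc2ccc(OCc3ccccc3)cc2)c(OC)cc(OCc2ccccc2)c1Cc1ccc(OCc2ccccc2)cc1 | intermediate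
16 | 1-(benzyloxy)-4-bromobenzene | Brc1ccc(OCc2ccccc2)cc1 | starting material
17 | 6-(2-ArA-ethyl)-2-oxo-2H-pyran-5-carbonyl chloride (not isolated) | ClC(=O)c1ccc(=O)oc1CCc1c(Cc2ccc(OCc3ccccc3)cc2)c(OC)cc(OCc2ccccc2)c1Cc1ccc(OCc2ccccc2)cc1 | intermediate
18 | [4-(benzyloxy)phenyl]zinc chloride (not isolated) | Cl[Zn]c1ccc(OCc2ccccc2)cc1 | intermediate
19 | 5-[4-(benzyloxy)benzoyl]-6-(2-ArA-ethyl)-2H-pyran-2-one | O=C(c1ccc(OCc2ccccc2)cc1)c1ccc(=O)oc1CCc1c(Cc2ccc(OCc3ccccc3)cc2)c(OC)cc(OCc2ccccc2)c1Cc1ccc(OCc2ccccc2)cc1 | intermediate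
20 | bromoacetaldehyde diethyl acetal | CCOC(CBr)OCC | starting material
21 | bromoacetaldehyde dibenzyl acetal | BrCC(OCc1ccccc1)OCc1ccccc1 | intermediate
22 | 1,1-bis(benzyloxy)ethene | C=C(OCc1ccccc1)OCc1ccccc1 | intermediate
23 | 6-[4-(benzyloxy)benzoyl]-8,8-bis(benzyloxy)-1-(2-ArA-ethyl)-2-oxabicyclo[2.2.2]oct-5-en-3-one (racemic, not isolated) | O=C1OC2(CCc3c(Cc4ccc(OCc5ccccc5)cc4)c(OC)cc(OCc4ccccc4)c3Cc3ccc(OCc4ccccc4)cc3)CC(OCc3ccccc3)(OCc3ccccc3)C1C=C2C(=O)c1ccc(OCc2ccccc2)cc1 | intermediate
24 | [4-(benzyloxy)phenyl][4,4-bis(benzyloxy)-2-(2-ArA-ethyl)cyclohexa-1,5-dien-1-yl]methanone (not isolated) | O=C(c1ccc(OCc2ccccc2)cc1)C1=C(CCc2c(Cc3ccc(OCc4ccccc4)cc3)c(OC)cc(OCc3ccccc3)c2Cc2ccc(OCc3ccccc3)cc2)CC(OCc2ccccc2)(OCc2ccccc2)C=C1 | intermediate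
25 | [4-(benzyloxy)phenyl][4-(benzyloxy)-2-(2-ArA-ethyl)phenyl]methanone | O=C(c1ccc(OCc2ccccc2)cc1)c1ccc(OCc2ccccc2)cc1CCc1c(Cc2ccc(OCc3ccccc3)cc2)c(OC)cc(OCc2ccccc2)c1Cc1ccc(OCc2ccccc2)cc1 | intermediate
26 | [4-(benzyloxy)phenyl][4-(benzyloxy)-2-(2-ArA-ethyl)phenyl]methanol (racemic) | OC(c1ccc(OCc2ccccc2)cc1)c1ccc(OCc2ccccc2)cc1CCc1c(Cc2ccc(OCc3ccccc3)cc2)c(OC)cc(OCc2ccccc2)c1Cc1ccc(OCc2ccccc2)cc1 | intermediate
27 | 2,4-bis(4-hydroxybenzyl)-3-{2-[5-hydroxy-2-(4-hydroxybenzyl)phenyl]ethyl}-5-methoxyphenol | COc1cc(O)c(Cc2ccc(O)cc2)c(CCc2cc(O)ccc2Cc2ccc(O)cc2)c1Cc1ccc(O)cc1 | target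

Total step count: 13. Longest linear sequence: 11 (steps 1 to 8, then 11 to 13). Steps 9 and 10 form a two-step side branch.

Steps most likely to fail

**Step 11.**
- What may go wrong: addition at the fully substituted C6 terminus may be slow, because the aroyl group is twisted out of the pyrone plane and weakened by its para oxygen donor. A dipolar intermediate may be diverted through the aroyl oxygen. The ketene acetal may decay thermally before the diene is consumed.
- Fallback: it sets out from 14 and comes back at 25. It moves the cycloaddition onto the ester-activated pyrone, a 6-alkylcoumalate, which belongs to the best documented diene class for this reaction and whose ester carbonyl is a poor heterodiene.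
- Heating 14 with 22 (toluene, 110 °C) should give, by the same loss of CO2 and benzyl alcohol, tert-butyl 4-(benzyloxy)-2-(2-ArA-ethyl)benzoate F1.
- TFA in CH2Cl2 frees 4-(benzyloxy)-2-(2-ArA-ethyl)benzoic acid F2.
- (COCl)2 with catalytic DMF gives 4-(benzyloxy)-2-(2-ArA-ethyl)benzoyl chloride F3.
- Pd(PPh3)4-catalysed acylative Negishi coupling of F3 with arylzinc chloride 18, made from 16 as in step 8, delivers 25.

**Step 6.**
- What may go wrong: the stabilised anion of the Michael adduct may be reluctant to lactonise or may add a second propiolate. Forcing conditions may strip the tert-butyl ester and trigger decarboxylation.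
- Fallback: it sets out from 8 and comes back at 19, bypassing steps 5 to 8 by bringing the aroyl group in before the ring is made.
- Crossed Claisen condensation of 8 with commercial 4'-(benzyloxy)acetophenone (LiN(SiMe3)2, THF, -78 °C to rt) should give the strongly enolised 1-[4-(benzyloxy)phenyl]-5-ArA-pentane-1,3-dione F4.
- Michael addition of F4 to methyl propiolate 12 and enol lactonisation (Cs2CO3 cat., then toluene, 110 °C) leads directly to 19.
- The price is competition between two enol oxygens. The constitution of the pyrone would have to be proven by long-range C-H correlation and any isomer removed by chromatography.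

**Step 10.**
- What may go wrong: dehydrobromination may be incomplete, the ketene acetal may hydrolyse on work-up, and benzyl may migrate from O to C during purification.
- Fallback: it sets out from 19 and comes back at 25. It replaces the dialkyl ketene acetal by a silyl ketene acetal made through enolate O-silylation.
- Commercial benzyl acetate with LiN(iPr)2 and tBuMe2SiCl (THF/DMPU, -78 °C) should give 1-(benzyloxy)-1-[(tert-butyldimethylsilyl)oxy]ethene F5.
- Heating F5 with 19 in toluene, then treating the crude product with Bu4NF/AcOH, collapses the silylated material to [4-(benzyloxy)phenyl][4-hydroxy-2-(2-ArA-ethyl)phenyl]methanone F6.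
- Any portion that aromatised by losing the silanol is already 25, so benzylation of the crude phenol (BnBr, K2CO3, DMF) funnels all material into 25.

Further compounds
F1 | step 11 | tert-butyl 4-(benzyloxy)-2-(2-ArA-ethyl)benzoate | CC(C)(C)OC(=O)c1ccc(OCc2ccccc2)cc1CCc1c(Cc2ccc(OCc3ccccc3)cc2)c(OC)cc(OCc2ccccc2)c1Cc1ccc(OCc2ccccc2)cc1
F2 | step 11 | 4-(benzyloxy)-2-(2-ArA-ethyl)benzoic acid | OC(=O)c1ccc(OCc2ccccc2)cc1CCc1c(Cc2ccc(OCc3ccccc3)cc2)c(OC)cc(OCc2ccccc2)c1Cc1ccc(OCc2ccccc2)cc1
F3 | step 11 | 4-(benzyloxy)-2-(2-ArA-ethyl)benzoyl chloride | ClC(=O)c1ccc(OCc2ccccc2)cc1CCc1c(Cc2ccc(OCc3ccccc3)cc2)c(OC)cc(OCc2ccccc2)c1Cc1ccc(OCc2ccccc2)cc1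
F4 | step 6 | 1-[4-(benzyloxy)phenyl]-5-ArA-pentane-1,3-dione | O=C(CC(=O)CCc1c(Cc2ccc(OCc3ccccc3)cc2)c(OC)cc(OCc2ccccc2)c1Cc1ccc(OCc2ccccc2)cc1)c1ccc(OCc2ccccc2)cc1
F5 | step 10 | 1-(benzyloxy)-1-[(tert-butyldimethylsilyl)oxy]ethene | C=C(OCc1ccccc1)O[Si](C)(C)C(C)(C)C
F6 | step 10 | [4-(benzyloxy)phenyl][4-hydroxy-2-(2-ArA-ethyl)phenyl]methanone | O=C(c1ccc(OCc2ccccc2)cc1)c1ccc(O)cc1CCc1c(Cc2ccc(OCc3ccccc3)cc2)c(OC)cc(OCc2ccccc2)c1Cc1ccc(OCc2ccccc2)cc1
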